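**Retrosynthetic overview**

1. The C6 4‑methoxybenzoate comes from acylation; C10–OH and C4–OH both come from stereoretentive C–B oxidation; C6–OH comes from a C4‑hydroxyl‑directed ketone reduction; C10–B comes from copper‑catalysed 1,6‑borylation of a 6‑oxo‑7,9‑dienone, anti to the C1 methyl.
2. That dienone aldol comes from the [3+2] adduct by base: loss of a temporary C10 silyloxy group, then retro‑aldol/aldol equilibration of C4 and C5 under thermodynamic control.
3. Key disconnection: the cyclopentane (bonds C2–C3 and C4–C5) is made by SmI2‑catalysed formal [3+2] cycloaddition of a bicyclo[5.1.0]oct‑4‑en‑2‑one with 2‑isopropylvinyl‑Bpin. The enabling feature is that C6, taken as a ketone, is bonded directly to ring‑fusion C5, and C1–C2–C5 are closed as a cyclopropane fused to the seven‑membered ring; the C2–C5 bond, absent from the target, is made in order to be cleaved.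
4. The seven‑membered ring is closed before that by ring‑closing metathesis (C8=C9) on a cis‑disubstituted cyclopropane; the cyclopropane and the C1 configuration come from an enantioselective intramolecular cyclopropanation of a dienyl diazoacetate.
5. Ring order: cyclopropane (as a fused lactone), then the seven‑membered ring, then the five‑membered ring with loss of the cyclopropane.

Key step: step 7

Remark on numbering: daucane numbering is used for the target and all bicyclic intermediates (C1 ring‑fusion carbon with the C15 methyl, C2, C3, C4 carbinol carbon with isopropyl, C5 ring‑fusion CH, C6 ester carbon, C7, C8 with the C14 methyl, C9, C10 carbinol carbon).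
Remark on stereochemistry: C10 is left as both epimers from 6 to 14 (SMILES leave it open), because it becomes sp2 in step 9 and is set afresh in step 10.
Assumption: boronate 12 is taken as a catalogue compound; otherwise it is one step from 3‑methylbut‑1‑yne by copper‑catalysed α‑selective hydroboration. In step 3, whichever enantiomer of the rhodium catalyst gives the drawn cyclopropane is used.

**Step 1**
Reactants: 1 methacrolein; 2 vinylmagnesium bromide
Product: 3 rac‑2‑methylpenta‑1,4‑dien‑3‑ol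
Conditions: THF, −78 to 0 °C; aq. NH4Cl
Reagents that add atoms: none
Why: 1,2‑addition of the vinyl Grignard reagent to the enal (Grignard addition); the carbinol centre (future C10) is left racemic on purpose because it is erased in step 9.

**Step 2**
Reactants: 3 rac‑2‑methylpenta‑1,4‑dien‑3‑ol
Product: 5 2‑methylpenta‑1,4‑dien‑3‑yl diazoacetate, via bromoacetate 4 (not isolated)
Conditions: BrCH2COBr, NaHCO3, MeCN, 0 °C; then TsNHNHTs, DBU, THF, 0 °C
Reagents that add atoms: bromoacetyl bromide BrCC(Br)=O; N,N'‑ditosylhydrazine Cc1ccc(cc1)S(=O)(=O)NNS(=O)(=O)c1ccc(C)cc1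
Why: O‑acylation followed by N‑alkylation of the ditosylhydrazine and base‑induced loss of two sulfinates (diazoacetate synthesis from a bromoacetate), which should leave both alkenes untouched.

**Step 3**
Reactants: 5 2‑methylpenta‑1,4‑dien‑3‑yl diazoacetate
Product: 6 (1R,5S)‑4‑ethenyl‑5‑methyl‑3‑oxabicyclo[3.1.0]hexan‑2‑one (both C4 epimers)
Conditions: Rh2(MPPIM)4 (1 mol %, antipode giving 1R,5S), CH2Cl2, reflux, slow addition of 5
Reagents that add atoms: none
Why: intramolecular rhodium‑carbenoid cyclopropanation of the more nucleophilic 1,1‑disubstituted alkene; the chiral dirhodium carboxamidate controls the alkene face, so both carbinol enantiomers should give the (1R,5S)‑cyclopropane (future C5 and C1), and the cis‑fused lactone holds the future C6 and C10 arms cis.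

**Step 4**
Reactants: 6 (1R,5S)‑4‑ethenyl‑5‑methyl‑3‑oxabicyclo[3.1.0]hexan‑2‑one
Product: 8 (1R,2S)‑2‑{1‑[(tert‑butyldimethylsilyl)oxy]prop‑2‑en‑1‑yl}‑N‑methoxy‑N,2‑dimethylcyclopropane‑1‑carboxamide, via hydroxy amide 7 (not isolated)
Conditions: MeNH(OMe)·HCl, iPrMgCl, THF, −20 °C; then TBSOTf, 2,6‑lutidine, CH2Cl2, 0 °C
Reagents that add atoms: N,O‑dimethylhydroxylamine hydrochloride CNOC.Cl; tert‑butyldimethylsilyl triflate CC(C)(C)[Si](C)(C)OS(=O)(=O)C(F)(F)F
Why: Weinreb aminolysis of the lactone by the magnesium amide, then immediate O‑silylation to prevent relactonisation; no stereocentre is touched.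

**Step 5**
Reactants: 8 silyl ether Weinreb amide; 9 (2‑methylprop‑2‑en‑1‑yl)magnesium chloride
Product: 10 1‑[(1R,2S)‑2‑{1‑[(tert‑butyldimethylsilyl)oxy]prop‑2‑en‑1‑yl}‑2‑methylcyclopropyl]‑3‑methylbut‑3‑en‑1‑one
Conditions: THF, −78 to −20 °C; cold aq. NH4Cl
Reagents that add atoms: none
Why: Weinreb ketone synthesis; the chelated tetrahedral intermediate should prevent over‑addition, and the cold neutral quench should keep the β,γ‑alkene out of conjugation.

**Step 6**
Reactants: 10 dienyl cyclopropyl ketone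
Product: 11 (1R,7S)‑6‑[(tert‑butyldimethylsilyl)oxy]‑4,7‑dimethylbicyclo[5.1.0]oct‑4‑en‑2‑one
Conditions: second‑generation Grubbs catalyst RuCl2(=CHPh)(H2IMes)(PCy3) (5 mol %), PhMe, 80 °C, high dilution
Reagents that add atoms: none
Why: ring‑closing metathesis closes the seven‑membered ring at the trisubstituted C8=C9 alkene, helped by the cis‑cyclopropane that holds the two alkene arms together.

**Step 7**
Reactants: 11 bicyclo[5.1.0]octenone; 12 4,4,5,5‑tetramethyl‑2‑(3‑methylbut‑1‑en‑2‑yl)‑1,3,2‑dioxaborolane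
Product: 13 cis‑fused 10‑[(tert‑butyldimethylsilyl)oxy]‑4‑(pinacolboryl)dauc‑8‑en‑6‑one (C1 as in 20; C5–H syn to C15, boron syn to C6, i.e. 4‑epi,5‑epi relative to 20)
Conditions: SmI2 (20 mol %), Sm powder (20 mol %), 12 (3 equiv), THF, 55 °C
Reagents that add atoms: none
Why: Proposed new method: electron transfer from SmI2 to the C6 ketone gives a ketyl whose cyclopropane fragments at the external C2–C5 bond to a trivalent samarium enolate (C6=C5) and a primary C2 radical, which adds to the CH2 terminus of 12; the resulting tertiary α‑boryl radical at C4 closes 5‑exo‑trig on C5 of the enolate, and back electron transfer from the new ketyl returns SmI2 (radical relay, catalytic in samarium). The closest known reaction type is the SmI2‑catalysed formal [3+2] cycloaddition of alkyl cyclopropyl ketones, bicyclic ones included, with alkynes and alkenes; new here are the α‑branched vinylboronate, which must give a fully substituted C–B carbon beside a quaternary centre, and the β,γ‑unsaturated bicyclo[5.1.0]octenone. C1 is untouched and keeps its configuration; the closure should place C4 syn to the C2 tether (cis ring fusion at C5) with boron on the side of the C6 oxygen and the bulkier isopropyl group outward, but this kinetic sense is not relied on because C4 and C5 are equilibrated in step 9. The selectivity that matters is cleavage of the external rather than the internal (C1–C5) cyclopropane bond, which the ring fusion should secure by holding C2–C5 in overlap with the carbonyl π system and C1–C5 near its nodal plane; the nucleophilic primary radical is polarity‑matched with the boron‑substituted alkene and has only 4‑exo or 5‑endo paths to the C8=C9 alkene.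

**Step 8**
Reactants: 13 cis‑fused β‑boryl ketone
Product: 14 cis‑fused 10‑[(tert‑butyldimethylsilyl)oxy]‑4‑hydroxydauc‑8‑en‑6‑one (4‑epi,5‑epi relative to 20)
Conditions: NaBO3·4H2O, THF/H2O, rt
Reagents that add atoms: sodium perborate [Na+].[Na+].O[B-]1(O)OO[B-](O)(O)OO1
Why: oxidation of the tertiary C–B bond by 1,2‑migration to oxygen with retention (boronate oxidation); any conjugation or elimination that starts under the mild base only anticipates step 9.

**Step 9**
Reactants: 14 cis‑fused aldol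
Product: 15 trans‑fused 4‑hydroxydauca‑7,9‑dien‑6‑one (C1, C4 and C5 as in 20)
Conditions: KOtBu (0.3 equiv), tBuOH/THF, 0 °C to rt; AcOH
Reagents that add atoms: none
Why: deprotonation at C7 triggers vinylogous E1cB loss of the C10 silanolate from either C10 epimer to give the 7,9‑dienone, and alkoxide‑mediated retro‑aldol/aldol equilibration of the C4–C5 bond should then funnel the kinetic adduct to the thermodynamic aldol, which is expected to be the trans‑fused isomer with isopropyl anti to C6 and remote from the C1 methyl and with C4–OH hydrogen‑bonded to the C6 carbonyl.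

**Step 10**
Reactants: 15 dienone aldol
Product: 16 4‑hydroxy‑10‑(pinacolboryl)dauc‑8‑en‑6‑one (boron at C10 in the place and orientation of the C10 oxygen of 20)
Conditions: CuCl (10 mol %), Xantphos (10 mol %), NaOtBu (15 mol %), B2pin2, MeOH (2 equiv), THF, 0 °C
Reagents that add atoms: bis(pinacolato)diboron CC1(C)OB(OC1(C)C)B1OC(C)(C)C(C)(C)O1
Why: copper‑catalysed 1,6‑conjugate borylation; the borylcopper should add to the unhindered distal C10 on the face opposite the pseudoaxial C1 methyl, and protonation of the dienolate at C7 by MeOH restores the C8=C9 alkene.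

**Step 11**
Reactants: 16 δ‑boryl β,γ‑enone
Product: 17 (6S)‑10‑(pinacolboryl)dauc‑8‑ene‑4,6‑diol (other centres as in 20)
Conditions: Me4NBH(OAc)3, MeCN/AcOH, −30 °C
Reagents that add atoms: none
Why: Evans–Saksena reduction; ligand exchange at the C4 hydroxyl and intramolecular hydride delivery to C6 from the face of that hydroxyl should give the 1,3‑anti diol, i.e. the C6 alcohol on the face opposite C4–OH.

**Step 12**
Reactants: 17 diol boronate; 18 4‑methoxybenzoyl chloride
Product: 19 (6S)‑4‑hydroxy‑10‑(pinacolboryl)dauc‑8‑en‑6‑yl 4‑methoxybenzoate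
Conditions: pyridine, DMAP (cat.), CH2Cl2, 0 °C to rt
Reagents that add atoms: none
Why: DMAP‑catalysed acylation of the only secondary hydroxyl; the tertiary C4–OH and the C10 boronate should be inert under these conditions.

**Step 13**
Reactants: 19 ester boronate
Product: 20 (3R,3aS,4S,8R,8aS)‑3,8‑dihydroxy‑6,8a‑dimethyl‑3‑(propan‑2‑yl)‑1,2,3,3a,4,5,8,8a‑octahydroazulen‑4‑yl 4‑methoxybenzoate
Conditions: NaBO3·4H2O, THF/H2O, 0 °C to rt
Reagents that add atoms: sodium perborate [Na+].[Na+].O[B-]1(O)OO[B-](O)(O)OO1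
Why: oxidation of the secondary allylic boronate by 1,2‑migration with retention gives the C10 alcohol without allylic transposition, under conditions that should spare the ester.

**Compound list**

1 | methacrolein (2‑methylprop‑2‑enal) | C=C(C)C=O | starting material
2 | vinylmagnesium bromide | C=C[Mg]Br | starting material
3 | rac‑2‑methylpenta‑1,4‑dien‑3‑ol | C=CC(O)C(C)=C | intermediate
4 | 2‑methylpenta‑1,4‑dien‑3‑yl bromoacetate | C=CC(OC(=O)CBr)C(C)=C | intermediate
5 | 2‑methylpenta‑1,4‑dien‑3‑yl diazoacetate | C=CC(OC(=O)C=[N+]=[N-])C(C)=C | intermediate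
6 | (1R,5S)‑4‑ethenyl‑5‑methyl‑3‑oxabicyclo[3.1.0]hexan‑2‑one, both C4 epimers | O=C1OC(C=C)[C@@]2(C)C[C@@H]12 | intermediate
7 | (1R,2S)‑2‑(1‑hydroxyprop‑2‑en‑1‑yl)‑N‑methoxy‑N,2‑dimethylcyclopropane‑1‑carboxamide, carbinol epimers | CON(C)C(=O)[C@@H]1C[C@]1(C)C(O)C=C | intermediate
8 | (1R,2S)‑2‑{1‑[(tert‑butyldimethylsilyl)oxy]prop‑2‑en‑1‑yl}‑N‑methoxy‑N,2‑dimethylcyclopropane‑1‑carboxamide | CON(C)C(=O)[C@@H]1C[C@]1(C)C(O[Si](C)(C)C(C)(C)C)C=C | intermediate
9 | (2‑methylprop‑2‑en‑1‑yl)magnesium chloride | C=C(C)C[Mg]Cl | starting material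
10 | 1‑[(1R,2S)‑2‑{1‑[(tert‑butyldimethylsilyl)oxy]prop‑2‑en‑1‑yl}‑2‑methylcyclopropyl]‑3‑methylbut‑3‑en‑1‑one | C=C(C)CC(=O)[C@@H]1C[C@]1(C)C(O[Si](C)(C)C(C)(C)C)C=C | intermediate
11 | (1R,7S)‑6‑[(tert‑butyldimethylsilyl)oxy]‑4,7‑dimethylbicyclo[5.1.0]oct‑4‑en‑2‑one | O=C1CC(C)=CC(O[Si](C)(C)C(C)(C)C)[C@@]2(C)C[C@@H]12 | intermediate
12 | 4,4,5,5‑tetramethyl‑2‑(3‑methylbut‑1‑en‑2‑yl)‑1,3,2‑dioxaborolane | C=C(C(C)C)B1OC(C)(C)C(C)(C)O1 | starting material
13 | cis‑fused 10‑[(tert‑butyldimethylsilyl)oxy]‑4‑(pinacolboryl)dauc‑8‑en‑6‑one, 4‑epi,5‑epi relative to 20 | O=C1CC(C)=CC(O[Si](C)(C)C(C)(C)C)[C@@]2(C)CC[C@](B3OC(C)(C)C(C)(C)O3)(C(C)C)[C@@H]12 | intermediate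
14 | cis‑fused 10‑[(tert‑butyldimethylsilyl)oxy]‑4‑hydroxydauc‑8‑en‑6‑one, 4‑epi,5‑epi relative to 20 | O=C1CC(C)=CC(O[Si](C)(C)C(C)(C)C)[C@@]2(C)CC[C@](O)(C(C)C)[C@@H]12 | intermediate
15 | trans‑fused 4‑hydroxydauca‑7,9‑dien‑6‑one, C1, C4, C5 as in 20 | O=C1C=C(C)C=C[C@@]2(C)CC[C@@](O)(C(C)C)[C@H]12 | intermediate
16 | 4‑hydroxy‑10‑(pinacolboryl)dauc‑8‑en‑6‑one, C1, C4, C5, C10 as in 20 | O=C1CC(C)=C[C@@H](B3OC(C)(C)C(C)(C)O3)[C@@]2(C)CC[C@@](O)(C(C)C)[C@H]12 | intermediate
17 | (6S)‑10‑(pinacolboryl)dauc‑8‑ene‑4,6‑diol | O[C@H]1CC(C)=C[C@@H](B3OC(C)(C)C(C)(C)O3)[C@@]2(C)CC[C@@](O)(C(C)C)[C@H]12 | intermediate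
18 | 4‑methoxybenzoyl chloride | COc1ccc(cc1)C(Cl)=O | starting material
19 | (6S)‑4‑hydroxy‑10‑(pinacolboryl)dauc‑8‑en‑6‑yl 4‑methoxybenzoate | COc1ccc(cc1)C(=O)O[C@H]1CC(C)=C[C@@H](B3OC(C)(C)C(C)(C)O3)[C@@]2(C)CC[C@@](O)(C(C)C)[C@H]12 | intermediate
20 | (3R,3aS,4S,8R,8aS)‑3,8‑dihydroxy‑6,8a‑dimethyl‑3‑(propan‑2‑yl)‑1,2,3,3a,4,5,8,8a‑octahydroazulen‑4‑yl 4‑methoxybenzoate | COc1ccc(C(=O)O[C@H]2CC(C)=C[C@@H](O)[C@@]3(C)CC[C@@](O)(C(C)C)[C@H]23)cc1 | target

**Step count and risks**

Total step count: 13. Longest linear sequence: 13 steps (1 to 20); 12 and 18 enter as purchased reagents.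

Step 7 (proposed new method). What may go wrong: fragmentation of the internal C1–C5 cyclopropane bond (ring enlargement through the tertiary radical), or slow addition of the primary radical to the hindered boronate with reduction of the radical and loss of the catalyst. The fallback uses known reactions only and runs from 11 to 15. Trimethylsilyl iodide (CH2Cl2, −40 °C, then aqueous work‑up) opens the cyclopropane by iodide attack at the CH2 carbon and gives 5‑[(tert‑butyldimethylsilyl)oxy]‑6‑(iodomethyl)‑3,6‑dimethylcyclohept‑3‑en‑1‑one F1. Keck radical allylation with tributyl[2‑(propan‑2‑yl)prop‑2‑en‑1‑yl]stannane and AIBN (PhH, 80 °C) forms the C2–C3 bond and gives the 6‑(4‑methyl‑3‑methylidenepentyl) ketone F2. Lemieux–Johnson cleavage (OsO4 cat., NaIO4, 2,6‑lutidine, dioxane/H2O) of the unhindered 1,1‑disubstituted alkene gives the 1,6‑diketone F3. The conditions of step 9 then eliminate the silanol and close C4–C5 by aldol addition under the same thermodynamic control, arriving at 15.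

Step 9. What may go wrong: the equilibrium in the flattened dienone may rest on the cis‑fused aldol, or the aldol may lose water to the C4=C5 enone. The fallback runs from 14 to 20, keeps the C10 oxygen and moves the equilibration to the less flattened mono‑enone; it needs the (10R)‑epimer of 14, obtained by carrying only the exo‑vinyl isomer of 6. Bu4NF/AcOH gives the cis‑fused 4,10‑dihydroxydauc‑8‑en‑6‑one F4. KOtBu (0.2 equiv, tBuOH) conjugates the alkene to C7=C8 and equilibrates the aldol there; excess KOtBu and an AcOH quench at −78 °C (kinetic α‑protonation of the dienolate) then return the β,γ‑enone as the trans‑fused 4,10‑dihydroxydauc‑8‑en‑6‑one F5. TBSOTf/2,6‑lutidine silylates only the secondary hydroxyl and gives the 10‑silyl ether F6. Me4NBH(OAc)3 gives the 6‑alcohol F7, 18 with DMAP gives the 6‑(4‑methoxybenzoate) F8, and Bu4NF releases 20.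

Step 3. What may go wrong: carbenoid addition to the vinyl group instead of the isopropenyl group, or weak enantiofacial control. The fallback runs from 1 to 6 and removes the competing alkene. Lithium (trimethylsilyl)acetylide adds to 1 to give 2‑methyl‑5‑(trimethylsilyl)pent‑1‑en‑4‑yn‑3‑ol F9. Its diazoacetate F10 is made as in step 2. The same rhodium catalyst, of the appropriate handedness, then gives (1R,5S)‑5‑methyl‑4‑[(trimethylsilyl)ethynyl]‑3‑oxabicyclo[3.1.0]hexan‑2‑one F11. Bu4NF removes silicon to give the ethynyl lactone F12, and semihydrogenation (H2, Pd/CaCO3–Pb(OAc)2, quinoline) gives 6.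

**Further compounds**

F1 | step 7 | 5‑[(tert‑butyldimethylsilyl)oxy]‑6‑(iodomethyl)‑3,6‑dimethylcyclohept‑3‑en‑1‑one | O=C1CC(C)=CC(O[Si](C)(C)C(C)(C)C)[C@@](C)(CI)C1
F2 | step 7 | 5‑[(tert‑butyldimethylsilyl)oxy]‑3,6‑dimethyl‑6‑(4‑methyl‑3‑methylidenepentyl)cyclohept‑3‑en‑1‑one | O=C1CC(C)=CC(O[Si](C)(C)C(C)(C)C)[C@@](C)(CCC(=C)C(C)C)C1
F3 | step 7 | 5‑[(tert‑butyldimethylsilyl)oxy]‑3,6‑dimethyl‑6‑(4‑methyl‑3‑oxopentyl)cyclohept‑3‑en‑1‑one | O=C1CC(C)=CC(O[Si](C)(C)C(C)(C)C)[C@@](C)(CCC(=O)C(C)C)C1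
F4 | step 9 | cis‑fused (10R)‑4,10‑dihydroxydauc‑8‑en‑6‑one, 4‑epi,5‑epi relative to 20 | O=C1CC(C)=C[C@@H](O)[C@@]2(C)CC[C@](O)(C(C)C)[C@@H]12
F5 | step 9 | trans‑fused 4,10‑dihydroxydauc‑8‑en‑6‑one, configuration as in 20 | O=C1CC(C)=C[C@@H](O)[C@@]2(C)CC[C@@](O)(C(C)C)[C@H]12
F6 | step 9 | 10‑[(tert‑butyldimethylsilyl)oxy]‑4‑hydroxydauc‑8‑en‑6‑one, configuration as in 20 | O=C1CC(C)=C[C@@H](O[Si](C)(C)C(C)(C)C)[C@@]2(C)CC[C@@](O)(C(C)C)[C@H]12
F7 | step 9 | (6S)‑10‑[(tert‑butyldimethylsilyl)oxy]dauc‑8‑ene‑4,6‑diol | O[C@H]1CC(C)=C[C@@H](O[Si](C)(C)C(C)(C)C)[C@@]2(C)CC[C@@](O)(C(C)C)[C@H]12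
F8 | step 9 | (6S)‑10‑[(tert‑butyldimethylsilyl)oxy]‑4‑hydroxydauc‑8‑en‑6‑yl 4‑methoxybenzoate | COc1ccc(cc1)C(=O)O[C@H]1CC(C)=C[C@@H](O[Si](C)(C)C(C)(C)C)[C@@]2(C)CC[C@@](O)(C(C)C)[C@H]12
F9 | step 3 | 2‑methyl‑5‑(trimethylsilyl)pent‑1‑en‑4‑yn‑3‑ol | C=C(C)C(O)C#C[Si](C)(C)C
F10 | step 3 | 2‑methyl‑5‑(trimethylsilyl)pent‑1‑en‑4‑yn‑3‑yl diazoacetate | C=C(C)C(OC(=O)C=[N+]=[N-])C#C[Si](C)(C)C
F11 | step 3 | (1R,5S)‑5‑methyl‑4‑[(trimethylsilyl)ethynyl]‑3‑oxabicyclo[3.1.0]hexan‑2‑one | O=C1OC(C#C[Si](C)(C)C)[C@@]2(C)C[C@@H]12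
F12 | step 3 | (1R,5S)‑4‑ethynyl‑5‑methyl‑3‑oxabicyclo[3.1.0]hexan‑2‑one | O=C1OC(C#C)[C@@]2(C)C[C@@H]12
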